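The route rests on cutting C15'–C16', the exact midpoint of the unbranched (CH2)29 chain of the 30-hydroxytriacontanoyl residue, so that both C15 halves come from one feedstock, ω-pentadecalactone. The last step, a Ni–H hydroalkylation, joins the vinyl terminus of ent-17-hydroxylabda-7,13E-dien-15-yl pentadec-14-enoate to unprotected 15-iodopentadecan-1-ol and delivers the target without protecting groups. It exploits that this vinyl group is the only monosubstituted alkene: C7=C8 in ring B and C13=C14 in the side chain are trisubstituted. The ent-decalin stereocentres C5, C9 and C10 are bought with (−)-copalic acid, whose C8(17) methylene is transposed to the C7-ene C17-ol. A lipase then acylates O15 only.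

Key step: step 9

Remark: the ring stereocentres in the SMILES (5R,9S,10R, labdane numbering) are antipodal to the sclareol series, i.e. ent-labdane; (−)-copalic acid from copaiba oleoresin has this configuration and is taken as a purchasable natural product. Primed numbers refer to the acyl chain.

Step 1
Reactants: 1 ω-pentadecalactone
Product: 2 15-iodopentadecanoic acid
Conditions: 57% aq HI, AcOH, reflux, dark
Reagents that add atoms: hydrogen iodide, I
Why: Classical hydrohalic lactone cleavage, in which the protonated macrolactone is opened and iodide displaces oxygen at the primary O-alkyl carbon (SN2), should give the ω-iodo acid with all fifteen carbons kept.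

Step 2
Reactants: 2 15-iodopentadecanoic acid
Product: 3 pentadec-14-enoic acid
Conditions: KOtBu (3 equiv), THF, 0 °C to rt (2 added to the base); then 1 M HCl
Reagents that add atoms: none
Why: E2 dehydrohalogenation of the primary iodide by the bulky alkoxide, run on the carboxylate salt, should favour the terminal alkene over substitution.

Step 3
Reactants: 2 15-iodopentadecanoic acid
Product: 4 15-iodopentadecan-1-ol
Conditions: BH3·THF (1.5 equiv), THF, 0 °C to rt; then H2O
Reagents that add atoms: none
Why: Chemoselective borane reduction proceeds through an acyloxyborane and takes the carboxylic acid to the primary alcohol without touching the primary C–I bond.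

Step 4
Reactants: 5 (−)-copalic acid
Product: 6 isopropyl ent-labda-8(17),13E-dien-15-oate
Conditions: 2-iodopropane, K2CO3, DMF, 40 °C
Reagents that add atoms: 2-iodopropane, CC(C)I
Why: Carboxylate O-alkylation (SN2) leaves C5, C9, C10 and the 13E geometry alone, and the isopropyl ester makes alkoxide exchange with Al(OiPr)3 in step 6 degenerate.

Step 5
Reactants: 6 isopropyl ent-labda-8(17),13E-dien-15-oate
Product: 7 isopropyl ent-8,17-epoxylabd-13E-en-15-oate (8S, oxirane oxygen anti to the C10 methyl)
Conditions: mCPBA (1.1 equiv), CH2Cl2, 0 °C
Reagents that add atoms: mCPBA, O=C(OO)c1cccc(Cl)c1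
Why: The Prilezhaev epoxidation picks the electron-rich C8(17) methylene over the ester-conjugated C13=C14 bond and should attack mainly anti to the axial C10 methyl, and since C8 becomes sp2 again in step 6 any C8 epimer converges.

Step 6
Reactants: 7 isopropyl ent-8,17-epoxylabd-13E-en-15-oate
Product: 8 isopropyl ent-17-hydroxylabda-7,13E-dien-15-oate
Conditions: Al(OiPr)3 (2 equiv), toluene, reflux; aqueous work-up
Reagents that add atoms: none
Why: In this aluminium-alkoxide-promoted epoxide-to-allylic-alcohol isomerisation, aluminium activates the oxirane at tertiary C8 and a ligand alkoxide removes the accessible C7 proton in a cyclic syn elimination, giving C7=C8 and the C17 carbinol while C9 stays untouched.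

Step 7
Reactants: 8 isopropyl ent-17-hydroxylabda-7,13E-dien-15-oate
Product: 9 ent-labda-7,13E-diene-15,17-diol
Conditions: LiAlH4, Et2O, 0 °C; aqueous work-up
Reagents that add atoms: none
Why: 1,2-Reduction of a β,β-disubstituted enoate by LiAlH4 at 0 °C should give the allylic alcohol with the E geometry retained and no change at the ring stereocentres.

Step 8
Reactants: 9 ent-labda-7,13E-diene-15,17-diol; 3 pentadec-14-enoic acid (1.05 equiv)
Product: 10 ent-17-hydroxylabda-7,13E-dien-15-yl pentadec-14-enoate
Conditions: immobilised Candida antarctica lipase B, 4 Å molecular sieves, toluene, 45 °C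
Reagents that add atoms: none
Why: In this regioselective esterification by a lipase (serine hydrolase, EC 3.1.1.3), the acyl-enzyme from fatty acid 3 lies at the bottom of a narrow funnel that the chain-terminal C15 carbinol can reach as farnesol-type alcohols do, whereas the C17 carbinol on ring B next to C9 is too encumbered.

Step 9
Reactants: 10 ent-17-hydroxylabda-7,13E-dien-15-yl pentadec-14-enoate; 4 15-iodopentadecan-1-ol (2 equiv)
Product: 11 ent-17-hydroxylabda-7,13E-dien-15-yl 30-hydroxytriacontanoate (target)
Conditions: NiBr2·diglyme (10 mol %), 4,4'-di-tert-butyl-2,2'-bipyridine (15 mol %), (EtO)2MeSiH (3 equiv), Na2CO3 (3 equiv), DMA/THF, 30 °C; aq NH4Cl work-up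
Reagents that add atoms: none
Why: Nickel-hydride-catalysed anti-Markovnikov reductive hydroalkylation of a 1-alkene with a primary alkyl iodide: silane and carbonate convert the bipyridine–nickel halide into Ni–H, which inserts into the C14'=C15' vinyl group of 10 with nickel on terminal C15', while low-valent nickel abstracts iodine from 4 to give the HO(CH2)15 radical; radical capture gives a dialkylnickel(III) that reductively eliminates the C15'–C16' bond. This is the known NiH olefin/alkyl halide coupling (reductive olefin hydrocarbonation), a reaction type established for unactivated 1-alkenes and primary iodides in the presence of esters and free hydroxyl groups, so it is only applied here to a new pair of partners. No ring is closed and no stereocentre is formed; C5, C9, C10 and the 13E geometry are spectators. The decisive selectivity is among three alkenes and is secured by substitution: only the vinyl group is monosubstituted, whereas C7=C8 of ring B and C13=C14 of the side chain are trisubstituted and should not insert into the encumbered Ni–H at 30 °C. Linear regiochemistry follows from the preference for the primary alkylnickel, and survival of the O15 allylic ester rests on iodine abstraction from a primary iodide being much faster than ionisation of a 3,3-disubstituted allyl carboxylate. The cheap iodide 4 is used in excess to absorb its own hydrodehalogenation and homocoupling.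

Compound list
1 | ω-pentadecalactone (oxacyclohexadecan-2-one) | O=C1CCCCCCCCCCCCCCO1 | starting material
2 | 15-iodopentadecanoic acid | OC(=O)CCCCCCCCCCCCCCI | intermediate
3 | pentadec-14-enoic acid | OC(=O)CCCCCCCCCCCCC=C | intermediate
4 | 15-iodopentadecan-1-ol | OCCCCCCCCCCCCCCCI | intermediate
5 | (−)-copalic acid, (5R,9R,10R)-ent-labda-8(17),13E-dien-15-oic acid | C/C(=C\C(=O)O)CC[C@@H]1C(=C)CC[C@@H]2C(C)(C)CCC[C@@]12C | starting material
6 | isopropyl (5R,9R,10R)-ent-labda-8(17),13E-dien-15-oate | C/C(=C\C(=O)OC(C)C)CC[C@@H]1C(=C)CC[C@@H]2C(C)(C)CCC[C@@]12C | intermediate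
7 | isopropyl (5R,8S,9S,10R)-ent-8,17-epoxylabd-13E-en-15-oate, oxirane O anti to the C10 methyl | C/C(=C\C(=O)OC(C)C)CC[C@@H]1[C@]3(CO3)CC[C@@H]2C(C)(C)CCC[C@@]12C | intermediate
8 | isopropyl (5R,9S,10R)-ent-17-hydroxylabda-7,13E-dien-15-oate | C/C(=C\C(=O)OC(C)C)CC[C@@H]1C(CO)=CC[C@@H]2C(C)(C)CCC[C@@]12C | intermediate
9 | (5R,9S,10R)-ent-labda-7,13E-diene-15,17-diol | C/C(=C\CO)CC[C@@H]1C(CO)=CC[C@@H]2C(C)(C)CCC[C@@]12C | intermediate
10 | (5R,9S,10R)-ent-17-hydroxylabda-7,13E-dien-15-yl pentadec-14-enoate | C/C(=C\COC(=O)CCCCCCCCCCCCC=C)CC[C@@H]1C(CO)=CC[C@@H]2C(C)(C)CCC[C@@]12C | intermediate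
11 | (2E)-5-[(1S,4aR,8aR)-2-(hydroxymethyl)-5,5,8a-trimethyl-1,4,4a,5,6,7,8,8a-octahydronaphthalen-1-yl]-3-methylpent-2-en-1-yl 30-hydroxytriacontanoate | C/C(=C\COC(=O)CCCCCCCCCCCCCCCCCCCCCCCCCCCCCO)CC[C@@H]1C(CO)=CC[C@@H]2C(C)(C)CCC[C@@]12C | target

Total step count: 9. Longest linear sequence: 6 steps (5 → 6 → 7 → 8 → 9 → 10 → 11, steps 4–9).

Steps most likely to fail

Step 9. Three processes could erode the cross-coupling:
- Hydrodehalogenation and homocoupling of the iodide may outrun it.
- Chain walking of the alkylnickel may erode linear selectivity.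
- Nickel may slowly ionise the allylic ester or the silane may silylate the free hydroxyls.

The fallback sets out from 10 and comes back at 11.
- The vinyl group of 10 is hydroborated with 9-BBN-H (2.2 equiv, THF, rt; one equivalent is consumed by the C17 hydroxyl). Steric control spares both trisubstituted alkenes, and this should give the terminal B-alkyl-9-BBN O17-borinate F1.
- Without isolation this is coupled with 4 in a palladium-catalysed alkyl–alkyl Suzuki–Miyaura reaction (Pd(OAc)2, PCy3, K3PO4·H2O, THF, rt).
- The aqueous work-up frees the C17 hydroxyl to give 11.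

The nucleophile is thus preformed in a separate step, and the same C15'–C16' bond is made by two-electron transmetalation instead of radical capture.

Step 8. Regioselectivity may be lost through acylation at O17 or double acylation, or turnover may be slow with the bulky diterpene alcohol. The fallback sets out from 8 and comes back at 10, bypassing 9.
- Silylation (TBSCl, imidazole, DMF) gives the isopropyl 17-(tert-butyldimethylsilyloxy) ester F2.
- DIBAL-H (CH2Cl2, −78 °C) gives the 17-O-TBS 15-alcohol F3.
- Steglich esterification with 3 (EDC·HCl, DMAP, CH2Cl2) gives the 17-O-TBS pentadec-14-enoate F4.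
- HF·pyridine in THF removes the silyl group to give 10.

Step 6. Proton loss may occur from C9 instead of C7, or a 1,2-hydride shift of the activated oxirane may compete with elimination. The fallback sets out from 6 and comes back at 8, replacing steps 5 and 6.
- A Schenck ene reaction with singlet oxygen (O2, tetraphenylporphyrin, visible light, CH2Cl2, 0 °C) should deliver oxygen to C17 while abstracting the axial C7 hydrogen.
- The conjugated C13=C14 bond stays inert, so this gives the allylic 17-hydroperoxide F5.
- PPh3 reduces this hydroperoxide in the same flask to 8.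

Further compounds
F1 | step 9 | ent-17-(9-borabicyclo[3.3.1]nonan-9-yloxy)labda-7,13E-dien-15-yl 15-(9-borabicyclo[3.3.1]nonan-9-yl)pentadecanoate | C/C(=C\COC(=O)CCCCCCCCCCCCCCB5C6CCCC5CCC6)CC[C@@H]1C(COB3C4CCCC3CCC4)=CC[C@@H]2C(C)(C)CCC[C@@]12C
F2 | step 8 | isopropyl ent-17-(tert-butyldimethylsilyloxy)labda-7,13E-dien-15-oate | C/C(=C\C(=O)OC(C)C)CC[C@@H]1C(CO[Si](C)(C)C(C)(C)C)=CC[C@@H]2C(C)(C)CCC[C@@]12C
F3 | step 8 | ent-17-(tert-butyldimethylsilyloxy)labda-7,13E-dien-15-ol | C/C(=C\CO)CC[C@@H]1C(CO[Si](C)(C)C(C)(C)C)=CC[C@@H]2C(C)(C)CCC[C@@]12C
F4 | step 8 | ent-17-(tert-butyldimethylsilyloxy)labda-7,13E-dien-15-yl pentadec-14-enoate | C/C(=C\COC(=O)CCCCCCCCCCCCC=C)CC[C@@H]1C(CO[Si](C)(C)C(C)(C)C)=CC[C@@H]2C(C)(C)CCC[C@@]12C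
F5 | step 6 | isopropyl ent-17-hydroperoxylabda-7,13E-dien-15-oate | C/C(=C\C(=O)OC(C)C)CC[C@@H]1C(COO)=CC[C@@H]2C(C)(C)CCC[C@@]12C
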